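**Percent against molar.** Compare late J across the earlier runs, from 20.0 min on. It reads 5.33% of the D charged in epsilon at 0.54 M, 4.25% in delta at 0.80 M and 3.75% in alpha at 1.2 M. In these readings the percentage falls as the charge rises, though delta also differs in its loading, 0.25 mol% of X against 0.5 mol%, while [J] reads 28.8 mM, 34.0 mM and 45.0 mM.

| setting | epsilon | alpha | delta | flask |
|---|---|---|---|---|
| D | 0.54 M | 1.2 M | 0.80 M | 0.80 M |
| X | 0.5 mol% | 0.5 mol% | 0.25 mol% | 0.5 mol% |
| remark | run made earlier | run made earlier | run made earlier |  |
| time |  |  |  | 50 min |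

- epsilon (time / min: J / %, Z / %): 5.00: 4, 40; 8.00: 5, 46; 12.0: 6, 49; 20.0: 6, 54; 40.0: 4, 54; 60.0: 6, 54
- alpha (time / min: J / %, Z / %): 4.00: 5, 42; 12.0: 7, 53; 20.0: 3, 57; 30.0: 5, 57; 50.0: 3, 57; 60.0: 4, 57
- delta (time / min: J / %, Z / %): 12.0: 4, 40; 25.0: 4, 40; 40.0: 3, 40; 50.0: 5, 40; 60.0: 5, 39

(readings scatter by 1.5 percentage points)

- ratio of J to Z at 1.5 s
- ratio of J to Z at 50 min
- which of J and Z there is more of at 50 min

- the analysis behind the earlier runs scatters by 1.5 percentage points, standard deviation
- a reading or a percentage of Z counts all its forms, free or not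

**Bench rule.** You would treat J/Z as a fixed selectivity factor, 0.119 at the first alpha reading, and carry it back to 1.5 s. The border is a ratio: that reading stands at 4.00 min, 160 times later than the asked moment.

**Early end.** I assume that J grows out of Z, so J/Z starts from nothing and rises at first. A straight line back through that reading gives 7.44 × 10⁻⁴ at 1.5 s, which is a floor if the reading has already bent.

**Late end.** The mean of the three values of [J], 35.9 mM, is my late level of J: an estimate that takes one late [J] across these charges of D. The scatter does not exclude a constant percentage, but I commit to the late level. For the flask at 0.80 M it gives 4.49% of the charge. With Z near 55.5%, from the two runs at this loading, J/Z is 0.0809 at 50 min, and Z leads.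

**The forecast.** Citing “parallel formation at fixed selectivity”, it gave 0.11 at 1.5 s, 0.09 at 50 min, and Z ahead.

**The flask.** It gives 0.00170 at 1.5 s, above my floor, and 0.0698 at 50 min, with Z ahead: Z 54.8%, J 3.83%.

    Z + X ⇌ J + X, rate k1*[X]*[Z] forward; the back reaction follows from the equilibrium constant (K = 0.990, k = 34.0 L mol⁻¹ min⁻¹)
    2 D → E (k = 0.260 L mol⁻¹ min⁻¹)
    D + X ⇌ Z + X, rate k3*[D]*[X] forward; the back reaction follows from the equilibrium constant (K = 1.70, k = 93.0 L mol⁻¹ min⁻¹)
    X ⇌ Q (K = 0.930, k = 0.0580 min⁻¹)
    L ⇌ Z, rate k5*(cs5 - [Z]) while solid is left; crystals form when [Z] > cs5 (solubility = 30.0 mM, k = 0.920 min⁻¹)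

**The level.** At 50 min this flask holds 3.83% of J, or 30.6 mM, against the 4.49% from 35.9 mM, a gap smaller than one reading's scatter. The run without the crystallising out of Z shows what that step does here: J/Z at 50 min goes from 0.0698 to 1.09, and J leads.

**Second flask.** With 1.2 mol% of X at the same 0.80 M, the late level again gives 4.49% of J. Computed, that flask holds 3.70% of J and 70.1% of Z at 50 min, so J/Z is 0.0528.

All runs are calculated with made-up constants, and the scatter is random.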